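Temperature is the choice in front of you: teal stands at 25 °C and red at 0 °C, with the same charges and the same time.

| setting | dusk | dawn | summer | teal | red |
|---|---|---|---|---|---|
| substrate | 0.050 M | 0.050 M | 0.025 M | 0.050 M | 0.050 M |
| first nucleophile | 0.60 equiv | 0.90 equiv | 1.2 equiv | 1.20 equiv | 1.20 equiv |
| second nucleophile | 1.2 equiv | 1.2 equiv | 1.2 equiv | 1.20 equiv | 1.20 equiv |
| temperature | −5 °C | 12 °C | −5 °C | 25 °C | 0 °C |
| remark | run made earlier | run made earlier | run made earlier |  |  |
| time |  |  |  | 50 h | 50 h |

- dusk (time / h: target / %): 12.0: 5.5; 25.0: 7.8; 48.0: 11.3; 96.0: 11.6; 192: 11.9
- dawn (time / h: target / %): 6.00: 21.5; 12.0: 21.5; 25.0: 22.0; 40.0: 22.2; 72.0: 22.1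
- summer (time / h: target / %): 20.0: 13.4; 40.0: 16.6; 96.0: 19.2; 144: 17.7; 192: 17.7

(standard deviation of a reading: 0.5 percentage points)

- which flask leads in amount of target, in percent of the substrate charged ("all alike" within 1.5 percentage points) (teal / red / all alike)
- how much target is there at the end, in percent of the substrate charged: teal
- how much target is there at the end, in percent of the substrate charged: red

- what was read earlier has a scatter of 0.5 percentage points, one standard deviation
- a reading or a percentage of target counts all its forms, free or not

The dusk run looks contradictory. Its target levels off at 11.9% of the substrate, yet by that reading 80.2% of its first nucleophile is unspent, so target stops with reagent still at hand. I read this as the substrate being the limiting reagent, with the second nucleophile taking what the first did not.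

Then work with the fractions left, not the fractions made. If the two nucleophiles compete, each at a rate proportional to its own concentration, the logarithm of the fraction of first nucleophile left, divided by the same logarithm for the second, is a selectivity factor that holds through the run. I charge all substrate not in target to the second nucleophile. That gives 0.167 for dusk and 0.269 for dawn, both at 0.050 M.

Taking its logarithm as straight in temperature, the selectivity factor for red is 0.192 and for teal 0.388. As a working assumption, which readings of target cannot test, I let each flask spend across both nucleophiles as much as the substrate charged. Solving the two conditions together, I get 32.9% in teal and 21.9% in red.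

The forecast names teal as leader, with 30% (25% to 36%) in teal and 23% (19% to 27%) in red, and it opens: “The plateaus, not the rates, carry the information.” My teal stands above its figure and my red below, but the order is the same.

    second nucleophile + intermediate → other capture product (k = 2100 M⁻¹ h⁻¹, Ea = 38.0 kJ mol⁻¹)
    intermediate → solvolysis product (k = 43.1 h⁻¹, Ea = 73.0 kJ mol⁻¹)
    substrate → intermediate (k = 2.68 h⁻¹, Ea = 82.0 kJ mol⁻¹)
    first nucleophile + intermediate → target (k = 1260 M⁻¹ h⁻¹, Ea = 62.0 kJ mol⁻¹)
    crystals ⇌ target, rate k5*(cs5 - [target]) while solid is left; crystals form when [target] > cs5 (solubility = 8.00 mM, k = 2.44 h⁻¹)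
    first nucleophile → decomposition product (k = 2.17 × 10⁻⁴ h⁻¹, Ea = 110 kJ mol⁻¹)
    (constants at 25 °C)

The flasks give 31.5% in teal and 22.4% in red, so teal leads. Capture by the second nucleophile is the main reason red stays low: with that step taken away, red gives 64.6% instead of 22.4%. Red ends with 81% of its first nucleophile and 43% of its second, which reads as a selectivity factor of 0.248, above my 0.192. A neighbour of red with 3.00 equiv of first nucleophile ends with 56% of its second; red's factor then gives 40.2% of target, and that flask holds 40.3%.

The runs were computed with constants of no real substance; the scatter is artificial.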